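**Assumption:** the target has no sp³ stereocentres, so "single enantiomer" is moot. The only stereo-element is the (E)-enone, which is set in Step 3 and never touched afterwards.

## Retrosynthetic overview
1. Avoid the Claisen–Schmidt disconnection. Cut the aryl–C(=O) bond instead: a BF₃-mediated Friedel–Crafts acylation of resorcinol by a preformed (E)-cinnamic acid builds the 2',4'-dihydroxyaryl enone directly.
2. The prenyl group is carried through as an acid-stable allyl group (prenyl-phenols cyclise to chromans in Lewis acid). It is converted to prenyl in the last step by cross-metathesis with 2-methyl-2-butene.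
3. The allyl group comes from an aryl allyl ether Claisen rearrangement of vanillin's O-allyl ether. The (E)-cinnamic acid comes from a Doebner condensation. No rings are formed in this synthesis; both aromatic rings come from commercial materials.

## Forward route

**Step 1**
Reactants: **1** vanillin; **2** allyl bromide
Product: **3** 4-(allyloxy)-3-methoxybenzaldehyde
Conditions: K₂CO₃, DMF, 60 °C
Reagents that add atoms: allyl bromide, C=CCBr
Why: Williamson O-alkylation of the most acidic phenol; no stereochemistry is involved.

**Step 2**
Reactant: **3**
Product: **4** 3-allyl-4-hydroxy-5-methoxybenzaldehyde (5-allylvanillin)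
Conditions: neat or o-dichlorobenzene, 190–200 °C (sealed tube or microwave), 1–2 h
Reagents that add atoms: none
Why: Aromatic Claisen [3,3] rearrangement followed by tautomerisation. C3 is blocked by OMe, so the allyl group goes only to C5, ortho to the oxygen.

**Step 3**
Reactants: **4**; **5** malonic acid
Product: **6** (E)-3-(3-allyl-4-hydroxy-5-methoxyphenyl)acrylic acid (5-allylferulic acid)
Conditions: pyridine, piperidine (cat.), 90 °C, then aq. HCl
Reagents that add atoms: malonic acid, OC(=O)CC(=O)O
Why: Knoevenagel–Doebner condensation with decarboxylation. It gives the (E)-alkene exclusively, the only stereo-element of the target, as in the standard vanillin → ferulic acid conversion.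

**Step 4 (key step)**
Reactants: **6**; **7** resorcinol
Product: **8** (E)-1-(2,4-dihydroxyphenyl)-3-(3-allyl-4-hydroxy-5-methoxyphenyl)prop-2-en-1-one
Conditions: BF₃·OEt₂ (solvent/promoter), 80 °C, 2 h; then aq. NaOAc, rt
Reagents that add atoms: resorcinol, Oc1cccc(O)c1
Why: Friedel–Crafts (Kostanecki-type) C-acylation of resorcinol, the same chemistry as resorcinol + AcOH/BF₃ → resacetophenone. Attack occurs at C4, para to one OH and ortho to the other, and the BF₂-chelate of the 2'-hydroxy ketone is hydrolysed on work-up. The allyl group is inert to these conditions, and the E-enone is retained.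

**Step 5**
Reactants: **8**; **9** 2-methyl-2-butene
Product: **10** abyssinone D, (E)-1-(2,4-dihydroxyphenyl)-3-(4-hydroxy-3-methoxy-5-(3-methylbut-2-en-1-yl)phenyl)prop-2-en-1-one
Conditions: Hoveyda–Grubbs II (5 mol %), 1,4-benzoquinone (10 mol %), 2-methyl-2-butene (30 equiv), CH₂Cl₂, 40 °C, sealed tube, 12 h
Reagents that add atoms: 2-methyl-2-butene, CC=C(C)C (propene is lost)
Why: Proposed new method: cross-metathesis converts the terminal allyl alkene into the prenyl alkene, ArCH₂CH=CH₂ + Me₂C=CHMe → ArCH₂CH=CMe₂ + CH₂=CHMe. The mechanistic reasoning is that the unhindered terminal olefin reacts far faster with the Ru carbene than the conjugated, H-bond-chelated chalcone olefin, and excess trisubstituted olefin drives propene out. Benzoquinone suppresses Ru–H allyl-to-propenyl isomerisation. The closest known reaction is the prenylation of allylarenes by CM with 2-methyl-2-butene. The E-enone is untouched, and there are no new stereocentres.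

## Checks
- **Target match:** the target SMILES has 1,2,3-trisubstituted B-ring carbons with OMe and OH adjacent and prenyl on the other side of OH, a 2',4'-dihydroxyphenyl ketone and an (E)-enone. Compound **10** has all of these.
- **Atom balance:** C₈H₈O₃ → C₁₁H₁₂O₃ (Steps 1, 2) → C₁₃H₁₄O₄ (Step 3, −H₂O −CO₂) → C₁₉H₁₈O₅ (Step 4, −H₂O) → C₂₁H₂₂O₅ (Step 5, +C₅H₁₀ −C₃H₆). This is the formula of the target.
- **Functional-group survival:** the aldehyde survives Claisen heating, the free phenols survive Steps 1–3, and the allyl group survives BF₃. The prenyl group is installed last, after all acid steps, so chroman cyclisation is avoided.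
- **Stereochemistry:** the only stereo-element, the E-olefin, is set in Step 3 and not altered later.

## Compound list
1 | vanillin | COc1cc(C=O)ccc1O | starting material
2 | allyl bromide | C=CCBr | starting material
3 | 4-(allyloxy)-3-methoxybenzaldehyde | COc1cc(C=O)ccc1OCC=C | intermediate
4 | 3-allyl-4-hydroxy-5-methoxybenzaldehyde | COc1cc(C=O)cc(CC=C)c1O | intermediate
5 | malonic acid | OC(=O)CC(=O)O | starting material
6 | (E)-3-(3-allyl-4-hydroxy-5-methoxyphenyl)acrylic acid | COc1cc(/C=C/C(=O)O)cc(CC=C)c1O | intermediate
7 | resorcinol | Oc1cccc(O)c1 | starting material
8 | (E)-allyl chalcone | COc1cc(/C=C/C(=O)c2ccc(O)cc2O)cc(CC=C)c1O | intermediate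
9 | 2-methyl-2-butene | CC=C(C)C | starting material
10 | abyssinone D | COc1cc(/C=C/C(=O)c2ccc(O)cc2O)cc(CC=C(C)C)c1O | target

**Total steps:** 5. **Longest linear sequence:** 5 (vanillin → 10). Resorcinol, malonic acid and 2-methyl-2-butene enter as single-step partners.

## Three steps most likely to fail
1. **Step 4 (Friedel–Crafts with an electron-rich p-hydroxycinnamic acid).** Risks are low conversion, oligomerisation, O-acylation or flavanone formation.
   Fallback: acetylate the B-ring phenol of **6**, make the acid chloride, form the resorcinol cinnamate ester, and run an AlCl₃ Fries rearrangement. Alternatively, abandon the C–C(=O) disconnection and use a Claisen–Schmidt of **4** with 2,4-dihydroxyacetophenone.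
2. **Step 5 (late-stage CM on a polyphenolic chalcone).** Risks are Ru poisoning by the phenols, allyl isomerisation, and CM at the enone.
   Fallback: do the CM earlier on aldehyde **4** to give 5-prenylvanillin, then finish with a base-mediated Claisen–Schmidt with 2,4-dihydroxyacetophenone, which avoids Lewis acid and Ru in the presence of the chalcone.
3. **Step 2 (thermal Claisen at ~200 °C).** Risks are decomposition or aldehyde oxidation.
   Fallback: skip Steps 1–2 and make **4** from commercial 5-bromovanillin by Pd-catalysed Suzuki coupling with allyl-Bpin.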